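- The target, P, is what I want from these flasks, and the isomer of the product, E, is what I fear. I follow the share s = P/(P + E), the selectivity of a run.

all flasks: substrate 0.30 M; catalyst 1.5 mM

| flask | coupling partner | remark | time |
|---|---|---|---|
| zeta | 0.027 M | run made earlier |  |
| delta | 0.091 M | run made earlier |  |
| Friday's | 0.0400 M |  | 8.0 h |
| Wednesday's | 0.0600 M |  | 8.0 h |
| Sunday's | 0.100 M |  | 8.0 h |
| Tuesday's | 0.150 M |  | 8.0 h |

| run | time / h | target / % | isomer of the product / % |
|---|---|---|---|
| zeta | 0.333 | 2.5 | 1.4 |
| zeta | 0.500 | 3.5 | 1.7 |
| zeta | 0.833 | 4.9 | 1.7 |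
| zeta | 1.33 | 3.5 | 0.7 |
| zeta | 2.50 | 5.2 | 0 |
| zeta | 4.00 | 4.5 | 0 |
| delta | 0.250 | 5.0 | 0 |
| delta | 0.833 | 9.9 | 0.9 |
| delta | 1.33 | 14.0 | 1.5 |
| delta | 2.00 | 14.3 | 1.9 |
| delta | 3.00 | 14.7 | 4.4 |
| delta | 4.00 | 13.3 | 3.4 |

(scatter of a reading: 1 percentage point)

- "hardly changes" means that all values lie within two and a half points (for a concentration: within two and a half percent of the largest)

1. share of target in all that became target or isomer of the product for Friday's, Wednesday's, Sunday's, Tuesday's, in this order
2. how that number moves from the first to the last of them (hardly changes / rises all the way / rises, then falls / falls, then rises / falls all the way)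

- First instants, in delta: target reads 5.0% at 0.250 h while isomer reads 0%. I take target as the kinetic product, with isomer coming from it.
- Middle, in delta: forming is fast, and target reads 14.0% by 1.33 h, early against 8.0 h. At 3.00 h, target and isomer together read 19.1% of the substrate. That is 63.0% of what the partner charge allows, so I read a stall with coupling partner left.
- Later, in delta: the slow step is what I expect to matter, target turning into isomer. I assume it is first order, so its clock holds no concentration.
- I set zeta aside for this: its isomer never reads above 1.7%, against a scatter of 1 percentage point.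
- I define the isomerisation clock κ = ln(1 + E/P)/t, the rate at which ln s falls 0.0699 h⁻¹. Delta's last two readings give 0.0699 h⁻¹, and that reading carries the scatter.
- In powers of ten, log10 s falls at 0.0304 h⁻¹ in delta's readings, which end at 4.00 h. I carry that pace on to 8.0 h and no further, as an estimate, and it costs 0.243 of a power.
- My reckoning is therefore 57.2% in each flask, with the charge changing the amounts but not the share.
- The forecast gives 74%, 76%, 79% and 83%, so the share rises all the way. Its ground is that “A larger charge spends more of the reaction at high partner concentration”. We part on the shape.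
- The flasks give 63.1%, 63.1%, 63.1% and 63.1%, so the share hardly changes.

    substrate + coupling partner + catalyst ⇌ target + catalyst, rate k1*[substrate]*[coupling partner]*[catalyst] forward; the back reaction follows from the equilibrium constant (K = 4.00 L mol⁻¹, k = 0.910 L² mol⁻² s⁻¹)
    target ⇌ isomer of the product (K = 1.90, k = 2.20 × 10⁻⁵ s⁻¹)

- In Friday's flask, the first step relaxes with a half-life of 0.261 h at 8.00 h, short against 8.0 h. At 8.00 h, Friday's target is made at 0.478 of the rate at which it is used up, each step taken net. Read back, κ is 0.0576 h⁻¹ in Friday's flask at 8.0 h and 0.0632 h⁻¹ in Tuesday's flask at 4.00 h, against delta's 0.0699 h⁻¹.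

The numbers in the tables stem from a simulated flask with constants of no real substance; noise was put on by code.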